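**Assumption:** the target SMILES contains no stereocentre and no stereogenic double bond, so the compound is achiral and no stereocontrol is needed.

## Retrosynthetic overview

1. Target ⇒ (double O‑demethylation) di‑O‑methyl depsidone ⇒ (lactonisation, seven‑membered ring) seco hydroxy acid ⇒ (SNAr diaryl ether) ring‑A fluoro‑aldehyde ester + 7‑hydroxychromanone.
2. Ring‑A fragment from 3,5‑difluorotoluene: formylation between the fluorines, mono‑SNAr with methoxide, bromination para to OMe, Pd alkoxycarbonylation.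
3. Chromanone fragment from coenzyme Q0: acetylhydroquinone, then Kabbe condensation in which the pyranone ring closes by intramolecular oxa‑Michael addition of the phenol onto the β,β‑dimethyl enone; then O‑benzylation and selective 7‑O‑demethylation.
4. Ring order: pyranone ring of the chromanone first, then the diaryl ether bond, then the central seven‑membered lactone ring last.

## Route

**Step 1**
Reactants: 1 3,5‑difluorotoluene
Product: 3 2,6‑difluoro‑4‑methylbenzaldehyde, via aryllithium 2 (not isolated)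
Conditions: n‑BuLi (1.05 equiv), THF, −78 °C, 1 h; DMF (1.5 equiv), −78 → 0 °C; aq. HCl
Reagents that add atoms: N,N‑dimethylformamide CN(C)C=O
Why: Directed ortho‑metalation at the most acidic C–H, flanked by both fluorines, followed by formylation of the aryllithium with DMF.

**Step 2**
Reactants: 3 2,6‑difluoro‑4‑methylbenzaldehyde
Product: 4 2‑fluoro‑6‑methoxy‑4‑methylbenzaldehyde
Conditions: NaOMe (1.05 equiv), MeOH, 0 → 50 °C
Reagents that add atoms: sodium methoxide [Na+].[O-]C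
Why: SNAr of a fluoride ortho to the formyl group; the new methoxy donor deactivates the ring so substitution stops at the mono stage.

**Step 3**
Reactants: 4 2‑fluoro‑6‑methoxy‑4‑methylbenzaldehyde
Product: 5 3‑bromo‑2‑fluoro‑6‑methoxy‑4‑methylbenzaldehyde
Conditions: NBS (1.05 equiv), cat. TFA, MeCN, 0 °C → rt, dark
Reagents that add atoms: N‑bromosuccinimide O=C1CCC(=O)N1Br
Why: Electrophilic aromatic bromination goes para to the methoxy group (also ortho to F and CH3, meta to CHO), the most activated free position.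

**Step 4**
Reactants: 5 3‑bromo‑2‑fluoro‑6‑methoxy‑4‑methylbenzaldehyde
Product: 6 benzyl 2‑fluoro‑3‑formyl‑4‑methoxy‑6‑methylbenzoate
Conditions: Pd(OAc)2 (5 mol %), Xantphos (10 mol %), CO (1–5 bar), BnOH (3 equiv), Et3N (2 equiv), toluene, 100 °C
Reagents that add atoms: carbon monoxide [C-]#[O+]; benzyl alcohol OCc1ccccc1
Why: Pd‑catalysed alkoxycarbonylation (oxidative addition, CO insertion, alcoholysis) turns the aryl bromide into the benzyl ester; aldehyde and aryl fluoride are inert under these conditions.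

**Step 5**
Reactants: 7 2,3‑dimethoxy‑5‑methyl‑1,4‑benzoquinone (coenzyme Q0)
Product: 9 1‑(2,5‑dihydroxy‑3,4‑dimethoxy‑6‑methylphenyl)ethan‑1‑one, via hydroquinone 8 (not isolated)
Conditions: H2 (1 atm), 10 % Pd/C, AcOH, rt; Ar purge; BF3·OEt2 (3 equiv), 90 °C; aq. NaOAc
Reagents that add atoms: acetic acid CC(=O)O
Why: Hydrogenation gives the air‑sensitive hydroquinone, which undergoes BF3‑mediated Friedel–Crafts (Fries‑type) C‑acetylation at its only unsubstituted ring carbon.

**Step 6**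
Reactants: 9 1‑(2,5‑dihydroxy‑3,4‑dimethoxy‑6‑methylphenyl)ethan‑1‑one
Product: 11 6‑hydroxy‑7,8‑dimethoxy‑2,2,5‑trimethylchroman‑4‑one, via hydroxyaryl enone 10 (not isolated)
Conditions: acetone (5 equiv), pyrrolidine (1 equiv), EtOH, 60 °C, Ar
Reagents that add atoms: acetone CC(C)=O
Why: Kabbe condensation: enamine aldol condensation with acetone gives the o‑hydroxyaryl β,β‑dimethyl enone, and the phenol ortho to the acyl group closes the pyranone ring by 6‑endo intramolecular oxa‑Michael addition (the other OH is meta and cannot reach).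

**Step 7**
Reactants: 11 6‑hydroxy‑7,8‑dimethoxy‑2,2,5‑trimethylchroman‑4‑one
Product: 12 6‑(benzyloxy)‑7,8‑dimethoxy‑2,2,5‑trimethylchroman‑4‑one
Conditions: BnBr (1.2 equiv), K2CO3 (2 equiv), DMF, 50 °C
Reagents that add atoms: benzyl bromide BrCc1ccccc1
Why: Williamson etherification of the only free phenol.

**Step 8**
Reactants: 12 6‑(benzyloxy)‑7,8‑dimethoxy‑2,2,5‑trimethylchroman‑4‑one
Product: 13 6‑(benzyloxy)‑7‑hydroxy‑8‑methoxy‑2,2,5‑trimethylchroman‑4‑one
Conditions: LiCl (5 equiv), DMF, 150 °C; dil. HCl work‑up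
Reagents that add atoms: none
Why: SN2 O‑demethylation by chloride is fastest at the 7‑OMe, which is twisted between two ortho oxygens and releases the phenoxide para to the ketone; the 8‑OMe and the benzyl ether would give non‑stabilised phenoxides.

**Step 9**
Reactants: 13 6‑(benzyloxy)‑7‑hydroxy‑8‑methoxy‑2,2,5‑trimethylchroman‑4‑one; 6 benzyl 2‑fluoro‑3‑formyl‑4‑methoxy‑6‑methylbenzoate
Product: 14 benzyl 2‑{[6‑(benzyloxy)‑8‑methoxy‑2,2,5‑trimethyl‑4‑oxochroman‑7‑yl]oxy}‑3‑formyl‑4‑methoxy‑6‑methylbenzoate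
Conditions: K2CO3 (1.5 equiv), DMF, 70 °C, Ar
Reagents that add atoms: none
Why: SNAr diaryl ether formation: the fluoride is activated by the ortho formyl and ortho ester groups, and the 7‑phenoxide is the only nucleophile present.

**Step 10**
Reactants: 14 diaryl ether benzyl ester
Product: 15 2‑[(6‑hydroxy‑8‑methoxy‑2,2,5‑trimethyl‑4‑oxochroman‑7‑yl)oxy]‑3‑formyl‑4‑methoxy‑6‑methylbenzoic acid
Conditions: H2 (1 atm), 10 % Pd/C, EtOAc, rt, stopped after 2 equiv H2
Reagents that add atoms: none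
Why: Hydrogenolysis cleaves the benzyl ester and benzyl ether together; the hindered, electron‑rich aryl aldehyde and the aryl ketone reduce much more slowly.

**Step 11**
Reactants: 15 seco hydroxy acid
Product: 16 di‑O‑methyl depsidone (target with both phenols as methyl ethers)
Conditions: DCC (1.5 equiv), DMAP (0.2 equiv), CH2Cl2 (0.005 M), rt
Reagents that add atoms: none
Why: Steglich‑type carbodiimide lactonisation; the diaryl ether holds the acid next to the only free phenol (6‑OH), so only the desired seven‑membered lactone can form.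

**Step 12**
Reactants: 16 di‑O‑methyl depsidone
Product: 17 target depsidone CNP0271978.0
Conditions: BBr3 (6 equiv), CH2Cl2, −78 °C → rt; H2O, 0 °C
Reagents that add atoms: none
Why: Lewis‑acid cleavage of both aryl methyl ethers with BBr3 (the OMe chelated to CHO first, then the 8‑OMe); aryl lactone, diaryl ether and chromanone are expected to survive at or below rt.

## Compound list

1 | 3,5‑difluorotoluene | Cc1cc(F)cc(F)c1 | starting material
2 | aryllithium: (2,6‑difluoro‑4‑methylphenyl)lithium | [Li]c1c(F)cc(C)cc1F | intermediate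
3 | 2,6‑difluoro‑4‑methylbenzaldehyde | O=Cc1c(F)cc(C)cc1F | intermediate
4 | 2‑fluoro‑6‑methoxy‑4‑methylbenzaldehyde | COc1cc(C)cc(F)c1C=O | intermediate
5 | 3‑bromo‑2‑fluoro‑6‑methoxy‑4‑methylbenzaldehyde | COc1cc(C)c(Br)c(F)c1C=O | intermediate
6 | benzyl 2‑fluoro‑3‑formyl‑4‑methoxy‑6‑methylbenzoate | COc1cc(C)c(C(=O)OCc2ccccc2)c(F)c1C=O | intermediate
7 | 2,3‑dimethoxy‑5‑methyl‑1,4‑benzoquinone (coenzyme Q0) | CC1=CC(=O)C(OC)=C(OC)C1=O | starting material
8 | hydroquinone: 2,3‑dimethoxy‑5‑methylbenzene‑1,4‑diol | Cc1cc(O)c(OC)c(OC)c1O | intermediate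
9 | 1‑(2,5‑dihydroxy‑3,4‑dimethoxy‑6‑methylphenyl)ethan‑1‑one | CC(=O)c1c(C)c(O)c(OC)c(OC)c1O | intermediate
10 | hydroxyaryl enone: 1‑(2,5‑dihydroxy‑3,4‑dimethoxy‑6‑methylphenyl)‑3‑methylbut‑2‑en‑1‑one | CC(C)=CC(=O)c1c(C)c(O)c(OC)c(OC)c1O | intermediate
11 | 6‑hydroxy‑7,8‑dimethoxy‑2,2,5‑trimethylchroman‑4‑one | Cc1c(O)c(OC)c(OC)c2OC(C)(C)CC(=O)c12 | intermediate
12 | 6‑(benzyloxy)‑7,8‑dimethoxy‑2,2,5‑trimethylchroman‑4‑one | Cc1c(OCc3ccccc3)c(OC)c(OC)c2OC(C)(C)CC(=O)c12 | intermediate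
13 | 6‑(benzyloxy)‑7‑hydroxy‑8‑methoxy‑2,2,5‑trimethylchroman‑4‑one | Cc1c(OCc3ccccc3)c(O)c(OC)c2OC(C)(C)CC(=O)c12 | intermediate
14 | benzyl 2‑{[6‑(benzyloxy)‑8‑methoxy‑2,2,5‑trimethyl‑4‑oxochroman‑7‑yl]oxy}‑3‑formyl‑4‑methoxy‑6‑methylbenzoate | COc1cc(C)c(C(=O)OCc2ccccc2)c(Oc3c(OCc4ccccc4)c(C)c5C(=O)CC(C)(C)Oc5c3OC)c1C=O | intermediate
15 | 2‑[(6‑hydroxy‑8‑methoxy‑2,2,5‑trimethyl‑4‑oxochroman‑7‑yl)oxy]‑3‑formyl‑4‑methoxy‑6‑methylbenzoic acid | COc1cc(C)c(C(=O)O)c(Oc2c(O)c(C)c3C(=O)CC(C)(C)Oc3c2OC)c1C=O | intermediate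
16 | di‑O‑methyl depsidone: the target with OMe ortho to CHO on ring A and OMe on ring B between the pyranone oxygen and the diaryl ether oxygen | Cc1cc(OC)c(C=O)c2c1C(=O)Oc1c(C)c3c(c(OC)c1O2)OC(C)(C)CC3=O | intermediate
17 | CNP0271978.0: depsidone (dibenzo[b,e][1,4]dioxepinone); ring A carries CH3, OH and CHO (CHO between the OH and the ether oxygen); ring B carries CH3 (next to the ester oxygen), OH (next to the ether oxygen) and a fused 2,2‑dimethyl‑2,3‑dihydropyran‑4‑one | Cc1cc(O)c(C=O)c2c1C(=O)Oc1c(C)c3c(c(O)c1O2)OC(C)(C)CC3=O | target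

## Step count and risks

Total step count: 12.
Longest linear sequence: 8 (steps 1–4 then 9–12, or steps 5–8 then 9–12).

Three steps most likely to fail:

**Step 9 (SNAr to a tetra‑ortho‑substituted diaryl ether).** Both partners are hindered and the phenoxide is stabilised by the para ketone, so conversion may be poor. The fallback forms the ester bond first and closes the seven‑membered ring by intramolecular SNAr. It sets out from 13 and 6. The 7‑OH of 13 is capped with MOMCl/i‑Pr2NEt in CH2Cl2 to give 6‑(benzyloxy)‑8‑methoxy‑7‑(methoxymethoxy)‑2,2,5‑trimethylchroman‑4‑one F1. Hydrogenolysis (H2, Pd/C, EtOAc) frees the 6‑OH to give 6‑hydroxy‑8‑methoxy‑7‑(methoxymethoxy)‑2,2,5‑trimethylchroman‑4‑one F2. Separately, 6 is hydrogenolysed to 2‑fluoro‑3‑formyl‑4‑methoxy‑6‑methylbenzoic acid F3. DCC/DMAP esterification of F2 with F3 gives the depside 8‑methoxy‑7‑(methoxymethoxy)‑2,2,5‑trimethyl‑4‑oxochroman‑6‑yl 2‑fluoro‑3‑formyl‑4‑methoxy‑6‑methylbenzoate F4. TFA in wet CH2Cl2 removes the MOM group to give 7‑hydroxy‑8‑methoxy‑2,2,5‑trimethyl‑4‑oxochroman‑6‑yl 2‑fluoro‑3‑formyl‑4‑methoxy‑6‑methylbenzoate F5. Cs2CO3 in DMF at rt then lets the 7‑phenoxide displace the fluoride, which comes back to the route at 16 (14 and 15 are bypassed). The 7‑phenoxide is the thermodynamically favoured anion, which should limit acyl migration before ring closure.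

**Step 8 (selective 7‑O‑demethylation beside a benzyl ether).** Chloride may also attack the benzyl group or react too slowly. The fallback reverses the order of deprotection and protection and sets out from 11. BCl3 (1.2 equiv, CH2Cl2, −78 → 0 °C) binds the free 6‑OH and cleaves only the neighbouring 7‑OMe through the five‑membered chelate, giving 6,7‑dihydroxy‑8‑methoxy‑2,2,5‑trimethylchroman‑4‑one F6. Its dianion (NaH 2.2 equiv, DMF, 0 °C) is benzylated with 1.0 equiv BnBr at the more basic, non‑conjugated 6‑oxide, because the 7‑oxide is delocalised into the para ketone. This comes back to the route at 13.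

**Step 4 (carbonylation of a bromide flanked by F and CH3, with a free aldehyde).** Oxidative addition or CO insertion may be sluggish and hydrodebromination may compete. The fallback replaces Pd catalysis by polar organometallic carboxylation and sets out from 5. Ethylene glycol with cat. TsOH (toluene, Dean–Stark) gives 2‑(3‑bromo‑2‑fluoro‑6‑methoxy‑4‑methylphenyl)‑1,3‑dioxolane F7. Br/Li exchange (n‑BuLi, THF, −78 °C, cold enough to avoid benzyne formation) gives [3‑(1,3‑dioxolan‑2‑yl)‑2‑fluoro‑4‑methoxy‑6‑methylphenyl]lithium F8. This is added to excess benzyl chloroformate at −78 °C to give benzyl 3‑(1,3‑dioxolan‑2‑yl)‑2‑fluoro‑4‑methoxy‑6‑methylbenzoate F9. Aqueous HCl in THF removes the acetal and comes back to the route at 6.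

## Further compounds

F1 | step 9 | 6‑(benzyloxy)‑8‑methoxy‑7‑(methoxymethoxy)‑2,2,5‑trimethylchroman‑4‑one | Cc1c(OCc3ccccc3)c(OCOC)c(OC)c2OC(C)(C)CC(=O)c12
F2 | step 9 | 6‑hydroxy‑8‑methoxy‑7‑(methoxymethoxy)‑2,2,5‑trimethylchroman‑4‑one | Cc1c(O)c(OCOC)c(OC)c2OC(C)(C)CC(=O)c12
F3 | step 9 | 2‑fluoro‑3‑formyl‑4‑methoxy‑6‑methylbenzoic acid | COc1cc(C)c(C(=O)O)c(F)c1C=O
F4 | step 9 | 8‑methoxy‑7‑(methoxymethoxy)‑2,2,5‑trimethyl‑4‑oxochroman‑6‑yl 2‑fluoro‑3‑formyl‑4‑methoxy‑6‑methylbenzoate | COc1cc(C)c(C(=O)Oc2c(C)c3C(=O)CC(C)(C)Oc3c(OC)c2OCOC)c(F)c1C=O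
F5 | step 9 | 7‑hydroxy‑8‑methoxy‑2,2,5‑trimethyl‑4‑oxochroman‑6‑yl 2‑fluoro‑3‑formyl‑4‑methoxy‑6‑methylbenzoate | COc1cc(C)c(C(=O)Oc2c(C)c3C(=O)CC(C)(C)Oc3c(OC)c2O)c(F)c1C=O
F6 | step 8 | 6,7‑dihydroxy‑8‑methoxy‑2,2,5‑trimethylchroman‑4‑one | Cc1c(O)c(O)c(OC)c2OC(C)(C)CC(=O)c12
F7 | step 4 | 2‑(3‑bromo‑2‑fluoro‑6‑methoxy‑4‑methylphenyl)‑1,3‑dioxolane | COc1cc(C)c(Br)c(F)c1C1OCCO1
F8 | step 4 | [3‑(1,3‑dioxolan‑2‑yl)‑2‑fluoro‑4‑methoxy‑6‑methylphenyl]lithium | COc1cc(C)c([Li])c(F)c1C1OCCO1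
F9 | step 4 | benzyl 3‑(1,3‑dioxolan‑2‑yl)‑2‑fluoro‑4‑methoxy‑6‑methylbenzoate | COc1cc(C)c(C(=O)OCc2ccccc2)c(F)c1C1OCCO1
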